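The synthesis rests on cutting the C7–CH2–C1' bridge on both sides of a methylene that is a formaldehyde carbon. On the carbocyclic ring of the quinolin-2-one, C7 is the only unsubstituted position ortho to C8–OH, because the other ortho atom is the fusion carbon C8a. An arylboronic acid esterified to O8 can therefore deliver formaldehyde to C7. From the boron-bound ortho-quinone methide it can then hand its own aryl group (C1', para to the benzyloxy donor) to the new CH2. One operation forms C7–CH2 and CH2–C1' and leaves O8–H free for sulfation. The precursor is the complete bicycle, 8-hydroxy-3-methoxyquinolin-2(1H)-one, with O8–H and N1–H unprotected.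

Key step: step 5

Remark on stereochemistry: the target has no stereocentre, no stereoaxis and no configured double bond. It is achiral, so there is no enantiomer to select and no step has to control configuration.
Remark on the sulfates: aryl sulfate monoesters are drawn as neutral hydrogen sulfates, as in the target SMILES. They would be handled as sodium salts, with the acid form released only at the very end.

Step 1
Reactants: 1 3-hydroxy-2-nitrobenzaldehyde
Product: 2 3-(benzyloxy)-2-nitrobenzaldehyde
Conditions: BnBr (1.1 equiv), K2CO3 (1.5 equiv), DMF, rt to 50 °C
Reagents that add atoms: benzyl bromide, BrCc1ccccc1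
Why: Williamson ether synthesis, in which carbonate fully deprotonates the acidic ortho-nitrophenol and the phenoxide displaces the primary benzylic bromide while aldehyde and nitro group stay inert, so that O8 is masked for the reduction and the basic ring closure by a group that later leaves under neutral hydrogenolysis.

Step 2
Reactants: 2 3-(benzyloxy)-2-nitrobenzaldehyde
Product: 3 2-amino-3-(benzyloxy)benzaldehyde
Conditions: Fe powder (5 equiv), NH4Cl, EtOH/H2O 4:1, 80 °C
Reagents that add atoms: none
Why: Béchamp-type iron reduction at near-neutral pH converts the nitro group into the aniline without touching the aldehyde or the benzyl ether, both of which would be at risk under catalytic hydrogenation, and the hydrogen-bonded aminoaldehyde with both ortho positions of nitrogen occupied condenses with itself only slowly and is carried on at once.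

Step 3
Reactants: 3 2-amino-3-(benzyloxy)benzaldehyde; 4 methoxyacetyl chloride
Product: 6 8-(benzyloxy)-3-methoxyquinolin-2(1H)-one, via methoxyacetanilide 5 (not isolated)
Conditions: 4 (1.2 equiv), Cs2CO3 (3.5 equiv), DMAc, 0 °C to rt; then 90 °C
Reagents that add atoms: none
Why: N-acylation followed by a Camps-type intramolecular aldol condensation, in which carbonate forms the amide enolate at the methoxy-bearing CH2, this carbon adds to the neighbouring formyl group in a 6-exo-trig closure (C3–C4) and water is lost on aromatisation to the 2-quinolone, so that the amide bond exists before the C3=C4 bond and no alkene geometry can stand in the way of the lactam, as it could in an olefination and nitro reduction sequence.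

Step 4
Reactants: 6 8-(benzyloxy)-3-methoxyquinolin-2(1H)-one
Product: 7 8-hydroxy-3-methoxyquinolin-2(1H)-one
Conditions: H2 (1 atm), 10% Pd/C, MeOH/THF, rt
Reagents that add atoms: none
Why: Catalytic hydrogenolysis of an aryl benzyl ether, under which the C3=C4 bond is safe because it is part of the aromatic pyridone ring, as is well established for 8-benzyloxyquinolin-2-ones at atmospheric pressure and room temperature.

Step 5
Reactants: 7 8-hydroxy-3-methoxyquinolin-2(1H)-one; 8 formaldehyde (charged as paraformaldehyde); 9 4-(benzyloxy)-3-methoxyphenylboronic acid
Product: 14 7-[4-(benzyloxy)-3-methoxybenzyl]-8-hydroxy-3-methoxyquinolin-2(1H)-one, via boronic half ester 10 (not isolated), via benzodioxaborin 11 (not isolated), via boron-bound ortho-quinone methide 12 (not isolated), via aryl borate 13 (not isolated)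
Conditions: 9 (1.2 equiv), PhCl, reflux, Dean–Stark; (CH2O)n (1.5 equiv), EtCO2H (0.3 equiv), reflux, Dean–Stark, then distil off part of the solvent; cool, HFIP (to PhCl/HFIP 1:1, 0.05 M), (PhO)2P(O)OH (10 mol %), H2O (1 equiv), 55 °C; pH 7 buffer work-up
Reagents that add atoms: none
Why: Proposed new method: azeotropic esterification hangs the arylboron unit on O8 (10), boron then binds formaldehyde and passes it through a cyclic six-membered transition state to C7, and condensation of the new CH2OH with B–OH gives benzodioxaborin 11, which up to this point is the known boronic-acid-templated ortho-hydroxymethylation of phenols. In ionising, poorly nucleophilic HFIP the phosphoric acid protonates the benzylic ring oxygen, the CH2–O bond breaks under the push of O8 and one water completes the coordination sphere of boron to give the zwitterionic ate complex 12, from which the aryl group moves by its ipso carbon C1' (para to the benzyloxy donor, hence a good migrating terminus) from boron to the exocyclic CH2 through a six-membered transition state made of B, O8, C8, C7, CH2 and C1'; hydrolysis of aryl borate 13 then frees O8–H and leaves boric acid. The closest known reaction types are the addition of aryl boronates to ortho-quinone methides and the Petasis reaction of salicylaldehydes, which runs through the same phenoxide-bound ate complex, and what is new is that one boronic acid serves first as template and then as carbon nucleophile, in one flask, with formaldehyde and a hydroxyquinolinone. No ring of the target is closed (the dioxaborin ring is a transient tether, closed by condensation and reopened by heterolysis) and no stereocentre is formed. The step needs attack at C7 and not at C5, the site that untethered electrophiles prefer in 8-hydroxyquinolin-2-ones, nor at C4 or N1, and this is secured by borylating O8 before formaldehyde is added, by delivering formaldehyde from that boron under weak-acid catalysis only, and by distilling off surplus formaldehyde before the stronger acid goes in. It also needs ipso transfer of the aryl group in preference to protodeboronation, Friedel–Crafts attack at C6' and solvent capture, which the tether, high dilution and a mild acid favour, while capture by water merely leads back towards 11, so that C–C bond formation is the only irreversible exit.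

Step 6
Reactants: 14 7-[4-(benzyloxy)-3-methoxybenzyl]-8-hydroxy-3-methoxyquinolin-2(1H)-one
Product: 15 7-[4-(benzyloxy)-3-methoxybenzyl]-3-methoxy-2-oxo-1,2-dihydroquinolin-8-yl hydrogen sulfate
Conditions: SO3·pyridine (4 equiv), pyridine, 45 °C; aq NaHCO3; C18 reversed phase (handled as the sodium salt)
Reagents that add atoms: sulfur trioxide–pyridine complex, [O-]S(=O)(=O)[n+]1ccccc1
Why: O-Sulfation of a phenol by a sulfur trioxide–amine complex, site-selective because O8–H is the only free phenol while the guaiacyl oxygen is still benzylated, any sulfonation at the lactam N1 or O2 being reversed in the bicarbonate work-up, which also replaces pyridinium, an inhibitor of benzyl ether hydrogenolysis, by sodium.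

Step 7
Reactants: 15 7-[4-(benzyloxy)-3-methoxybenzyl]-3-methoxy-2-oxo-1,2-dihydroquinolin-8-yl hydrogen sulfate
Product: 16 scolopendrine, 7-(4-hydroxy-3-methoxybenzyl)-3-methoxy-2-oxo-1,2-dihydroquinolin-8-yl hydrogen sulfate
Conditions: H2 (1 atm), 10% Pd/C, MeOH/H2O (pH 7–8), rt; filter; Dowex 50W (H+ form), 0 °C, lyophilise at once
Reagents that add atoms: none
Why: Catalytic hydrogenolysis of the aryl benzyl ether at neutral to slightly basic pH, where aryl sulfate salts, the diarylmethane CH2 and the pyridone ring are all inert, followed by a short cold cation exchange that gives the hydrogen sulfate form drawn for the target.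

Compound list
1 | 3-hydroxy-2-nitrobenzaldehyde | O=Cc1cccc(O)c1[N+](=O)[O-] | starting material
2 | 3-(benzyloxy)-2-nitrobenzaldehyde | O=Cc1cccc(OCc2ccccc2)c1[N+](=O)[O-] | intermediate
3 | 2-amino-3-(benzyloxy)benzaldehyde | Nc1c(C=O)cccc1OCc1ccccc1 | intermediate
4 | methoxyacetyl chloride | COCC(=O)Cl | starting material
5 | N-[2-(benzyloxy)-6-formylphenyl]-2-methoxyacetamide | COCC(=O)Nc1c(C=O)cccc1OCc1ccccc1 | intermediate
6 | 8-(benzyloxy)-3-methoxyquinolin-2(1H)-one | COc1cc2cccc(OCc3ccccc3)c2[nH]c1=O | intermediate
7 | 8-hydroxy-3-methoxyquinolin-2(1H)-one (precursor of the key step) | COc1cc2cccc(O)c2[nH]c1=O | intermediate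
8 | formaldehyde (charged as paraformaldehyde) | C=O | starting material
9 | 4-(benzyloxy)-3-methoxyphenylboronic acid | COc1cc(B(O)O)ccc1OCc1ccccc1 | starting material
10 | [4-(benzyloxy)-3-methoxyphenyl]boronic acid mono(3-methoxy-2-oxo-1,2-dihydroquinolin-8-yl) ester | COc1cc2cccc(OB(O)c3ccc(OCc4ccccc4)c(OC)c3)c2[nH]c1=O | intermediate
11 | 2-[4-(benzyloxy)-3-methoxyphenyl]-4H-1,3,2-dioxaborin fused across C7–C8 of 3-methoxyquinolin-2(1H)-one (O1 on C8, C4H2 on C7) | COc1cc2ccc3COB(c4ccc(OCc5ccccc5)c(OC)c4)Oc3c2[nH]c1=O | intermediate
12 | ate complex of 3-methoxy-7-methylidenequinoline-2,8(1H,7H)-dione bound through O8 to ArB(OH)2, Ar = 4-(benzyloxy)-3-methoxyphenyl | C=C1C=Cc2cc(OC)c(=O)[nH]c2C1=[O+][B-](O)(O)c1ccc(OCc2ccccc2)c(OC)c1 | intermediate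
13 | 7-[4-(benzyloxy)-3-methoxybenzyl]-3-methoxy-2-oxo-1,2-dihydroquinolin-8-yl dihydrogen borate | COc1cc(Cc2ccc3cc(OC)c(=O)[nH]c3c2OB(O)O)ccc1OCc1ccccc1 | intermediate
14 | 7-[4-(benzyloxy)-3-methoxybenzyl]-8-hydroxy-3-methoxyquinolin-2(1H)-one (product of the key step) | COc1cc(Cc2ccc3cc(OC)c(=O)[nH]c3c2O)ccc1OCc1ccccc1 | intermediate
15 | 7-[4-(benzyloxy)-3-methoxybenzyl]-3-methoxy-2-oxo-1,2-dihydroquinolin-8-yl hydrogen sulfate | COc1cc(Cc2ccc3cc(OC)c(=O)[nH]c3c2OS(=O)(=O)O)ccc1OCc1ccccc1 | intermediate
16 | scolopendrine (achiral) | COc1cc(Cc2ccc3cc(OC)c(=O)[nH]c3c2OS(=O)(=O)O)ccc1O | target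

Total step count: 7. Longest linear sequence: 7 steps (1 to 16). Compounds 4, 8 and 9 are bought and enter directly.

Steps most likely to fail

1. Step 5 (key step).
What may go wrong:
- slow hydroxymethylation, because C7 is only moderately nucleophilic
- protodeboronation of the electron-rich aryl–boron bond before transfer
- reluctant heterolysis of the primary benzylic C–O bond
- intermolecular Friedel–Crafts alkylation and oligomerisation
- reversible tying-up of formaldehyde at N1

The fallback uses known chemistry only, sets out from 7 and comes back at 14. Magnesium-mediated ortho-formylation (MgCl2, Et3N, paraformaldehyde, MeCN, reflux; Casnati–Skattebøl) relies on the same single free ortho position. It should give 8-hydroxy-3-methoxy-2-oxo-1,2-dihydroquinoline-7-carbaldehyde F1. The Grignard reagent [4-(benzyloxy)-3-methoxyphenyl]magnesium bromide F2 is made from commercial 1-(benzyloxy)-4-bromo-2-methoxybenzene and magnesium in THF. It is used in excess, because two equivalents are spent on O8–H and N1–H. It adds to the aldehyde to give racemic 7-{[4-(benzyloxy)-3-methoxyphenyl](hydroxy)methyl}-8-hydroxy-3-methoxyquinolin-2(1H)-one F3. Ionic hydrogenation of this doubly activated benzylic alcohol (Et3SiH, TFA, CH2Cl2, 0 °C) removes the hydroxyl group together with the transient stereocentre and gives 14.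

2. Step 3.
What may go wrong:
- self-condensation of the aminoaldehyde before acylation is complete
- stalling at the aldol stage without loss of water
- cleavage of the amide by the base at 90 °C

The fallback reverses the order of bond formation, sets out from 2 and comes back at 6. Horner–Wadsworth–Emmons olefination of 2 with commercial methyl 2-(dimethoxyphosphoryl)-2-methoxyacetate (DBU, LiCl, MeCN) should give methyl 3-[3-(benzyloxy)-2-nitrophenyl]-2-methoxyacrylate F4 as a mixture of alkene isomers. Iron in acetic acid at 80 °C reduces it to methyl 3-[2-amino-3-(benzyloxy)phenyl]-2-methoxyacrylate F5. The isomer of F5 with aryl and ester cis lactamises spontaneously. The other isomer is fed into the same irreversible closure by photoisomerisation (365 nm, dilute MeOH). Both converge on 6.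

3. Step 6.
What may go wrong:
- incomplete sulfation of a phenol that is flanked by the C7 benzyl group and hydrogen-bonded to N1–H
- hydrolytic loss of the sulfate during work-up and purification of a polar salt

The fallback installs a protected, neutral sulfate, sets out from 14 and comes back at 15. 2,2,2-Trichloroethyl chlorosulfate (Et3N, DMAP, THF, 0 °C to rt) should give 7-[4-(benzyloxy)-3-methoxybenzyl]-3-methoxy-2-oxo-1,2-dihydroquinolin-8-yl 2,2,2-trichloroethyl sulfate F6. This diester can be purified on silica gel. Reductive fragmentation of the trichloroethyl group (Zn, HCO2NH4, MeOH, rt) gives 15 as its ammonium salt, which is exchanged to sodium before step 7.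

Further compounds
F1 | step 5 | 8-hydroxy-3-methoxy-2-oxo-1,2-dihydroquinoline-7-carbaldehyde | COc1cc2ccc(C=O)c(O)c2[nH]c1=O
F2 | step 5 | [4-(benzyloxy)-3-methoxyphenyl]magnesium bromide | COc1cc([Mg]Br)ccc1OCc1ccccc1
F3 | step 5 | 7-{[4-(benzyloxy)-3-methoxyphenyl](hydroxy)methyl}-8-hydroxy-3-methoxyquinolin-2(1H)-one (racemic) | COc1cc(C(O)c2ccc3cc(OC)c(=O)[nH]c3c2O)ccc1OCc1ccccc1
F4 | step 3 | methyl 3-[3-(benzyloxy)-2-nitrophenyl]-2-methoxyacrylate (E/Z mixture) | COC(=O)C(OC)=Cc1cccc(OCc2ccccc2)c1[N+](=O)[O-]
F5 | step 3 | methyl 3-[2-amino-3-(benzyloxy)phenyl]-2-methoxyacrylate (E/Z mixture) | COC(=O)C(OC)=Cc1cccc(OCc2ccccc2)c1N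
F6 | step 6 | 7-[4-(benzyloxy)-3-methoxybenzyl]-3-methoxy-2-oxo-1,2-dihydroquinolin-8-yl 2,2,2-trichloroethyl sulfate | COc1cc(Cc2ccc3cc(OC)c(=O)[nH]c3c2OS(=O)(=O)OCC(Cl)(Cl)Cl)ccc1OCc1ccccc1
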